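**Retrosynthetic overview**

1. The strategy rests on the labdane rings A/B: a trans-decalin (C1–C10) whose C8 carries the exocyclic methylene C17 next to C9–H (the side-chain carbon) and whose quaternary C4 carries an oxygenated carbon (C18). This is the imprint of an epoxy-polyene radical cyclisation that ends by hydrogen loss.
2. The last C–C bonds are C4–C5 (ring A) and C9–C10 (ring B), made together by a Cp2TiCl cascade on a (3S,4S)-epoxy triene that is already attached to the protected core; the C3 hydroxyl left behind is then removed and C18 oxidised to the acid.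
3. The bicyclo[3.2.1]octane core (bonds C15–C8′ and C14–C13′) comes from a BF3-promoted (5+2) cycloaddition of a B-nor hydroxyquinone with the vinyl end of an (E)-3-methyl-1,3-diene that carries the acyclic chain.
4. The hydroxyquinone derives from dehydroabietic acid (C4′ carboxyl to methyl, ring-C oxygenation, Wolff contraction of ring B′, α-face hydroxylation at C7′); the diene derives from farnesol and 3-methyl-3-sulfolene.
5. Ring order: contracted ring B′, then the five- and seven-membered rings of the bicycle, then labdane ring A, then ring B.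

Key step: step 26

Remark on the chemistry: locants C1–C20 refer to the labdane half (C18 = oxygenated carbon on C4, C17 = methyl/methylene on C8) and C1′–C20′ to the 5(6→7)abeo-abietane half (ring-B carbon C7′ carries the exocyclic carbon C6′). Compounds 4–6 are racemic at the sulfolene carbon, which is destroyed in step 5. The primary oxygen on C4 is carried as a silyl ether and the core enol as a methoxymethyl ether, for the reasons given at steps 22 and 25.

**Diene fragment**

Step 1
Reactants: 1 (2E,6E)-farnesol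
Product: 2 (2E,6E)-farnesyl bromide
Conditions: PBr3 (0.4 equiv), Et2O, −10 °C
Reagents that add atoms: phosphorus tribromide, BrP(Br)Br
Why: SN2 bromination of the primary allylic alcohol through its phosphite ester at low temperature should proceed without allylic transposition or loss of the 2E geometry.

Step 2
Reactants: 2 (2E,6E)-farnesyl bromide; 3 3-methyl-2,5-dihydrothiophene 1,1-dioxide
Product: 4 2-farnesyl-3-methyl-2,5-dihydrothiophene 1,1-dioxide
Conditions: LiN(SiMe3)2 (added last), THF/HMPA (4:1), −78 °C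
Reagents that add atoms: none
Why: Alkylation of the α-sulfonyl carbanion, which is generated in the presence of the bromide so that it is trapped before ring opening, takes place at C2 next to the methyl-bearing alkene carbon, the position known for 3-methyl-3-sulfolene with prenyl-type bromides; the new stereocentre is racemic and irrelevant.

Step 3
Reactants: 4 2-farnesyl-3-methyl-2,5-dihydrothiophene 1,1-dioxide
Product: 5 2-[(2E,6E,10E)-12-hydroxy-3,7,11-trimethyldodeca-2,6,10-trienyl]-3-methyl-2,5-dihydrothiophene 1,1-dioxide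
Conditions: SeO2 (0.3 equiv), t-BuOOH, salicylic acid (cat.), CH2Cl2, 0 °C to rt; then NaBH4, MeOH, 0 °C
Reagents that add atoms: tert-butyl hydroperoxide, CC(C)(C)OO; selenium dioxide (oxygen-transfer catalyst), O=[Se]=O
Why: Selenium dioxide allylic oxidation (ene reaction, then [2,3]-sigmatropic shift) attacks the most electron-rich terminal trisubstituted alkene at its E-methyl group and gives the (E)-allylic alcohol, while the sulfolene alkene is electron-poor and the borohydride returns any over-oxidised enal to 5.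

Step 4
Reactants: 5 hydroxy sulfolene
Product: 6 tert-butyldiphenylsilyl ether of 5
Conditions: TBDPSCl, imidazole, CH2Cl2, rt
Reagents that add atoms: tert-butyl(chloro)diphenylsilane, CC(C)(C)[Si](Cl)(c1ccccc1)c1ccccc1
Why: Silylation of the primary allylic alcohol gives an ether that should survive the thermolysis and the Lewis acid of the cycloaddition and can later be removed by fluoride.

Step 5
Reactants: 6 silyl ether sulfolene
Product: 7 (2E,6E,10E,13E)-1-(tert-butyldiphenylsilyloxy)-2,6,10,14-tetramethylhexadeca-2,6,10,13,15-pentaene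
Conditions: toluene, NaHCO3, 110 °C
Reagents that add atoms: none
Why: Cheletropic extrusion of SO2 is disrotatory and turns the C2 substituent of the sulfolene outward, which should give only the (E)-4-substituted 3-methyl-1,3-diene.

**Hydroxyquinone fragment**

Step 6
Reactants: 8 dehydroabietic acid
Product: 9 dehydroabietinol (abieta-8,11,13-trien-18-ol)
Conditions: LiAlH4, THF, reflux
Reagents that add atoms: none
Why: Hydride reduction of the hindered carboxylic acid gives the neopentyl alcohol without touching a stereocentre.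

Step 7
Reactants: 9 dehydroabietinol
Product: 10 abieta-8,11,13-trien-18-yl 4-methylbenzenesulfonate
Conditions: TsCl, pyridine, DMAP (cat.), CH2Cl2, 0 °C to rt
Reagents that add atoms: 4-methylbenzenesulfonyl chloride, Cc1ccc(cc1)S(Cl)(=O)=O
Why: Sulfonylation of the primary alcohol turns C18–O into a leaving group.

Step 8
Reactants: 10 tosylate
Product: 11 abieta-8,11,13-triene
Conditions: LiBHEt3, THF, 65 °C
Reagents that add atoms: none
Why: SN2 hydride displacement by the strongly nucleophilic triethylborohydride, the reagent of choice for neopentyl sulfonates, turns C18 into the second methyl group on C4′.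

Step 9
Reactants: 11 abieta-8,11,13-triene
Product: 12 12-acetylabieta-8,11,13-triene
Conditions: AcCl, AlCl3, CH2Cl2, 0 °C
Reagents that add atoms: acetyl chloride, CC(Cl)=O
Why: Friedel–Crafts acylation goes to C12′, which is ortho to the isopropyl group and para to C8′, because C11′ is shielded by ring A and C14′ lies between the isopropyl group and C7′.

Step 10
Reactants: 12 aryl methyl ketone
Product: 13 abieta-8,11,13-trien-12-yl acetate (ferruginyl acetate)
Conditions: mCPBA, CF3CO2H (cat.), CH2Cl2, rt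
Reagents that add atoms: 3-chloroperbenzoic acid, OOC(=O)c1cccc(Cl)c1
Why: Baeyer–Villiger oxidation with migration of the aryl group, which has the higher migratory aptitude than methyl, places the oxygen on C12′.

Step 11
Reactants: 13 ferruginyl acetate
Product: 14 7-oxoabieta-8,11,13-trien-12-yl acetate (sugiol acetate)
Conditions: CrO3, AcOH/H2O, rt
Reagents that add atoms: chromium trioxide, O=[Cr](=O)=O
Why: Chromic acid benzylic oxidation converts the secondary benzylic C7′ methylene into the aryl ketone, while the acetate protects the ring against oxidative degradation.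

Step 12
Reactants: 14 sugiol acetate
Product: 16 12-benzyloxyabieta-8,11,13-trien-7-one, via sugiol 15 (not isolated)
Conditions: K2CO3, MeOH, rt; then BnBr, DMF, 50 °C
Reagents that add atoms: benzyl bromide, BrCc1ccccc1
Why: Methanolysis of the aryl acetate followed by Williamson etherification of the phenoxide in the same flask exchanges the base-labile acetate for a benzyl ether that tolerates the enolate chemistry ahead.

Step 13
Reactants: 16 sugiol benzyl ether
Product: 18 12-benzyloxy-6-diazoabieta-8,11,13-trien-7-one, via trifluoroacetyl ketone 17 (not isolated)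
Conditions: LiN(SiMe3)2, THF, −78 °C, CF3CO2CH2CF3; then MsN3, Et3N, H2O (1 equiv), MeCN, rt
Reagents that add atoms: methanesulfonyl azide, CS(=O)(=O)N=[N+]=[N-]; 2,2,2-trifluoroethyl trifluoroacetate (for 17 only), O=C(OCC(F)(F)F)C(F)(F)F
Why: Regitz-type detrifluoroacetylative diazo transfer: Claisen trifluoroacetylation of the C6′ enolate, the only enolisable position, activates C6′ for diazo transfer from the sulfonyl azide with loss of the trifluoroacetyl group, and C5′ is not enolised and keeps its configuration.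

Step 14
Reactants: 18 diazo ketone
Product: 20 methyl 12-benzyloxy-5(6→7)abeoabieta-8,11,13-trien-6-oate, via aryl ketene 19 (not isolated)
Conditions: hν (365 nm), MeOH, rt
Reagents that add atoms: methanol, CO
Why: Photochemical Wolff rearrangement: loss of N2 with 1,2-shift of the aryl carbon contracts ring B′ to the cyclopentane and methanol adds to the ketene; C5′ and C10′ are untouched and the new α-carbon, formed as an epimer mixture, is planarised in the next step.

Step 15
Reactants: 20 ring-contracted methyl ester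
Product: 21 methyl 12-benzyloxy-7α-hydroxy-5(6→7)abeoabieta-8,11,13-trien-6-oate
Conditions: KN(SiMe3)2, THF, −78 °C; 3-phenyl-2-(phenylsulfonyl)oxaziridine, −78 °C
Reagents that add atoms: 3-phenyl-2-(phenylsulfonyl)oxaziridine, O=S(=O)(c1ccccc1)N1OC1c1ccccc1
Why: Electrophilic enolate hydroxylation with an N-sulfonyloxaziridine: the oxidant should approach the benzylic ester enolate on the α-face, anti to the two β-methyl groups (on C4′ and C10′) that flank the β-face of C7′, which sets 7′α-OH with the ester carbon β.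

Step 16
Reactants: 21 α-hydroxy ester
Product: 22 12-benzyloxy-5(6→7)abeoabieta-8,11,13-triene-6,7α-diol
Conditions: LiAlH4, THF, 0 °C to rt
Reagents that add atoms: none
Why: Hydride reduction of the ester to the primary alcohol leaves the benzyl ether and the tertiary carbinol unchanged.

Step 17
Reactants: 22 diol
Product: 23 12-benzyloxy-7α-hydroxy-5(6→7)abeoabieta-8,11,13-trien-6-al
Conditions: SO3·pyridine, DMSO, iPr2NEt, CH2Cl2, 0 °C
Reagents that add atoms: none
Why: Parikh–Doering oxidation of the primary alcohol, an activated-sulfoxide method that does not cleave 1,2-diols, gives the aldehyde, whose quaternary α-carbon cannot epimerise.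

Step 18
Reactants: 23 α-hydroxy aldehyde
Product: 24 12-benzyloxy-6,6-dimethoxy-5(6→7)abeoabieta-8,11,13-trien-7α-ol
Conditions: HC(OMe)3, MeOH, PPTS (cat.), 40 °C
Reagents that add atoms: trimethyl orthoformate, COC(OC)OC
Why: Acid-catalysed acetalisation with the orthoformate as water scavenger masks the α-hydroxy aldehyde before it can undergo α-ketol ring expansion.

Step 19
Reactants: 24 benzyl ether acetal
Product: 25 6,6-dimethoxy-5(6→7)abeoabieta-8,11,13-triene-7α,12-diol
Conditions: H2 (1 atm), Pd/C (10% palladium on carbon), EtOAc, rt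
Reagents that add atoms: none
Why: Hydrogenolysis of the aryl benzyl ether under neutral conditions should leave the tertiary benzylic alcohol, which is deactivated by the neighbouring acetal carbon.

Step 20
Reactants: 25 phenol
Product: 29 7α,12-dihydroxy-6,6-dimethoxy-5(6→7)abeoabieta-8,12-diene-11,14-dione, via ortho-quinone 26 (not isolated), via thio-catechol 27 (not isolated), via thio-ortho-quinone 28 (not isolated)
Conditions: IBX, CHCl3/MeOH, rt; C6F5SH; then NaOH (aq), MeOH, O2, rt; HCl (aq) work-up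
Reagents that add atoms: 2-iodoxybenzoic acid, O=C1OI(=O)(O)c2ccccc12; sodium hydroxide, [Na+].[OH-]; pentafluorobenzenethiol (for 27 and 28 only), Fc1c(F)c(F)c(S)c(F)c1F
Why: Ortho-selective phenol oxidation by the iodine reagent gives the 11′,12′-quinone, thia-Michael addition at C14′ (the only unsubstituted ring carbon) and aerobic reoxidation give a vinylogous thioester, and addition–elimination of hydroxide delivers the 12′-hydroxy-11′,14′-quinone, a relay known for B-nor abietane phenols.

**Union and protection**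

Step 21
Reactants: 29 B-nor hydroxyquinone; 7 silyloxy pentaene
Product: 30 cycloadduct: 18-(TBDPS-oxy) (3E,5(10)E,8E,12E)-tetraene chain on C14 of the bicyclo[3.2.1]octenedione core (11′-enol free, 7′α-OH, 6′-dimethyl acetal)
Conditions: BF3·OEt2 (1.5 equiv), 2,6-di-tert-butylpyridine (0.2 equiv), CH2Cl2, −78 to −40 °C
Reagents that add atoms: none
Why: Perezone-type cationic (5+2) cycloaddition: the BF2 chelate of the hydroxyquinone reacts as a 2-oxidopentadienyl cation across C8′ and C13′ with the vinyl end of the diene, C15 bonding to the electrophilic C8′ and the allyl cation closing on C13′; attack on the α-face, anti to the C20′ methyl group and the 7′β-acetal, with the remaining diene alkene endo under the C9′–C11′–C12′ bridge, should set C8′, C13′ and C14 as in the target.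

Step 22
Reactants: 30 cycloadduct
Product: 31 11′-O-methoxymethyl ether of 30
Conditions: MOMCl, iPr2NEt, CH2Cl2, 0 °C
Reagents that add atoms: chloromethyl methyl ether, COCCl
Why: O-alkylation of the acidic enol of the 1,2-diketone masks a titanium-chelating group with an ether that survives fluoride and base and falls in the final acid step; the hindered tertiary alcohol should not react.

Step 23
Reactants: 31 methoxymethyl ether
Product: 32 allylic alcohol (18-OH) on the protected core
Conditions: Bu4NF, AcOH (1:1), THF, rt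
Reagents that add atoms: none
Why: Fluoride desilylation buffered with acetic acid frees the allylic alcohol without exposing the non-enolisable bridged 1,3-diketone to a basic nucleophile.

Step 24
Reactants: 32 allylic alcohol
Product: 33 (3S,4S)-3,4-epoxy-18-ol on the protected core
Conditions: Ti(OiPr)4 (1.1 equiv), L-(+)-diethyl tartrate (1.3 equiv), t-BuOOH, 4 Å molecular sieves, CH2Cl2, −20 °C
Reagents that add atoms: tert-butyl hydroperoxide, CC(C)(C)OO
Why: Sharpless asymmetric epoxidation touches only the allylic-alcohol alkene, and with L-(+)-diethyl tartrate the (E)-2-methylalk-2-en-1-ol gives the (2S,3S)-epoxy alcohol, that is C3 S and C4 S, by reagent control independent of the remote core.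

Step 25
Reactants: 33 epoxy alcohol
Product: 34 (3S,4S)-3,4-epoxide 18-O-TBS ether on the protected core (cyclisation precursor)
Conditions: TBSCl, imidazole, CH2Cl2, 0 °C to rt
Reagents that add atoms: tert-butyl(chloro)dimethylsilane, CC(C)(C)[Si](C)(C)Cl
Why: Silylation gives an ether that is a poor β-leaving group next to the coming C4 radical, cannot migrate to O3, is the larger of the two C4 substituents, and can be removed later without an alkoxide that could open the bridged diketone by retro-Claisen cleavage.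

**Key step and endgame**

Step 26
Reactants: 34 epoxy triene on the protected core
Product: 35 3β-hydroxy-18-(TBS-oxy)labda-8(17),12E-diene on the protected core
Conditions: Cp2TiCl2 (2.5 equiv), Mn dust (8 equiv), THF, rt, green Cp2TiCl solution added over 1 h to 34 (5 mM); aq NaH2PO4 work-up
Reagents that add atoms: none
Why: Cp2TiCl (trivalent titanium) opens the trisubstituted epoxide by single-electron transfer at the C4–O bond to give the tertiary C4 radical with the titanium alkoxide on C3, which is the established titanocene radical cyclisation of epoxypolyprenes. Ring A closes by 6-endo-trig attack of C4 on C5 of the C5=C10 alkene and ring B by 6-endo-trig attack of the new C10 radical on C9 of the C8=C9 alkene, both through chairs; a second Cp2TiCl captures the tertiary C8 radical and β-hydride loss toward C17 gives the exocyclic methylene. C3 (S, from the Sharpless epoxide) sits equatorial in the chair and relays the absolute sense to C5, C10 and C9, while the E geometry of both alkenes fixes the trans ring fusion (10β-methyl, 5α-H) and the equatorial side chain on C9 (9α-H). At the planar C4 radical the larger CH2OTBS group should take the pseudo-equatorial site, away from the developing 1,3-diaxial contact with the C10 methyl, so that C18 is α and the C4 methyl β. The cascade has to stop after two rings and spare the core: the C12=C13 alkene could only be reached by 4-exo or 5-endo closure, the silyl ether is a poor leaving group from the C4 radical or its titanium adduct, and slow addition keeps the reagent concentration low so that ring closure and epoxide opening outrun reduction of the α-alkoxy enone and the ketones.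

Step 27
Reactants: 35 cyclised secondary alcohol
Product: 36 3β-O-(imidazol-1-ylthiocarbonyl) derivative of 35
Conditions: 1,1′-thiocarbonyldiimidazole, DMAP (cat.), ClCH2CH2Cl, 70 °C
Reagents that add atoms: 1,1′-thiocarbonyldiimidazole, S=C(n1ccnc1)n1ccnc1
Why: Thioacylation of the equatorial secondary C3 alcohol (first half of the Barton–McCombie deoxygenation) should be selective because the tertiary C7′ alcohol is far more hindered.

Step 28
Reactants: 36 thiocarbonyl imidazolide
Product: 37 18-(TBS-oxy)labda-8(17),12E-diene on the protected core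
Conditions: Bu3SnH, AIBN (cat.), toluene, 90 °C
Reagents that add atoms: none
Why: Barton–McCombie radical deoxygenation: the stannyl radical adds to the thiocarbonyl group, β-scission gives the secondary C3 radical, which has no alkene within reach and takes hydrogen from the stannane, and C4 is not affected.

Step 29
Reactants: 37 silyl ether
Product: 38 labda-8(17),12E-dien-18-ol on the protected core
Conditions: HF·pyridine, pyridine, THF, 0 °C to rt
Reagents that add atoms: none
Why: Buffered fluoride desilylation frees the primary alcohol under conditions that the methoxymethyl enol ether, the acetal and the bridged diketone should tolerate.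

Step 30
Reactants: 38 primary alcohol
Product: 39 labda-8(17),12E-dien-18-al on the protected core
Conditions: Dess–Martin periodinane, NaHCO3, CH2Cl2, 0 °C to rt
Reagents that add atoms: none
Why: Dess–Martin oxidation of the neopentyl primary alcohol gives the aldehyde on quaternary C4, which cannot epimerise, and the tertiary alcohol is inert.

Step 31
Reactants: 39 aldehyde
Product: 40 labda-8(17),12E-dien-18-oic acid with 11′-O-methoxymethyl and 6′-dimethyl acetal groups
Conditions: NaClO2, NaH2PO4, 2-methyl-2-butene, t-BuOH/H2O, rt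
Reagents that add atoms: sodium chlorite, [Na+].[O-]Cl=O
Why: Pinnick oxidation converts the hindered aldehyde into the acid while the alkene scavenger removes hypochlorous acid before it can attack the exocyclic alkene or the enol ether.

Step 32
Reactants: 40 protected acid
Product: 41 CNP0124601.1
Conditions: 2 M HCl (aq), THF, rt
Reagents that add atoms: water, O
Why: Acid hydrolysis cleaves the two acetal-type groups, the methoxymethyl enol ether and the dimethyl acetal, under dilute aqueous conditions that should neither protonate the 1,1-disubstituted alkene nor trigger α-ketol rearrangement of the released hydroxy aldehyde.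

**Compound list**

1 | (2E,6E)-farnesol | CC(C)=CCC/C(C)=C/CC/C(C)=C/CO | starting material
2 | (2E,6E)-farnesyl bromide | CC(C)=CCC/C(C)=C/CC/C(C)=C/CBr | intermediate
3 | 3-methyl-2,5-dihydrothiophene 1,1-dioxide | CC1=CCS(=O)(=O)C1 | starting material
4 | 3-methyl-2-[(2E,6E)-3,7,11-trimethyldodeca-2,6,10-trienyl]-2,5-dihydrothiophene 1,1-dioxide (racemic at C2) | CC(C)=CCC/C(C)=C/CC/C(C)=C/CC1C(C)=CCS1(=O)=O | intermediate
5 | 2-[(2E,6E,10E)-12-hydroxy-3,7,11-trimethyldodeca-2,6,10-trienyl]-3-methyl-2,5-dihydrothiophene 1,1-dioxide | C/C(CO)=C\CC/C(C)=C/CC/C(C)=C/CC1C(C)=CCS1(=O)=O | intermediate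
6 | tert-butyldiphenylsilyl ether of 5 | C/C(CO[Si](c1ccccc1)(c1ccccc1)C(C)(C)C)=C\CC/C(C)=C/CC/C(C)=C/CC1C(C)=CCS1(=O)=O | intermediate
7 | (2E,6E,10E,13E)-1-(tert-butyldiphenylsilyloxy)-2,6,10,14-tetramethylhexadeca-2,6,10,13,15-pentaene | C/C(CO[Si](c1ccccc1)(c1ccccc1)C(C)(C)C)=C\CC/C(C)=C/CC/C(C)=C/C/C=C(\C)C=C | intermediate
8 | dehydroabietic acid | CC(C)C1=CC2=C(C=C1)[C@]3(CCC[C@@]([C@@H]3CC2)(C)C(=O)O)C | starting material
9 | dehydroabietinol | CC(C)C1=CC2=C(C=C1)[C@]3(CCC[C@@]([C@@H]3CC2)(C)CO)C | intermediate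
10 | abieta-8,11,13-trien-18-yl 4-methylbenzenesulfonate | CC(C)C1=CC2=C(C=C1)[C@]3(CCC[C@@]([C@@H]3CC2)(C)COS(=O)(=O)c4ccc(C)cc4)C | intermediate
11 | abieta-8,11,13-triene | CC(C)C1=CC2=C(C=C1)[C@]3(CCCC([C@@H]3CC2)(C)C)C | intermediate
12 | 12-acetylabieta-8,11,13-triene | CC(C)C1=CC2=C(C=C1C(C)=O)[C@]3(CCCC([C@@H]3CC2)(C)C)C | intermediate
13 | abieta-8,11,13-trien-12-yl acetate | CC(C)C1=CC2=C(C=C1OC(C)=O)[C@]3(CCCC([C@@H]3CC2)(C)C)C | intermediate
14 | 7-oxoabieta-8,11,13-trien-12-yl acetate | CC(C)C1=CC2=C(C=C1OC(C)=O)[C@]3(CCCC([C@@H]3CC2=O)(C)C)C | intermediate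
15 | sugiol (12-hydroxyabieta-8,11,13-trien-7-one) | CC(C)C1=CC2=C(C=C1O)[C@]3(CCCC([C@@H]3CC2=O)(C)C)C | intermediate (not isolated)
16 | 12-benzyloxyabieta-8,11,13-trien-7-one | CC(C)C1=CC2=C(C=C1OCc4ccccc4)[C@]3(CCCC([C@@H]3CC2=O)(C)C)C | intermediate
17 | 12-benzyloxy-6-(trifluoroacetyl)abieta-8,11,13-trien-7-one (C6 epimers and enol forms) | CC(C)C1=CC2=C(C=C1OCc4ccccc4)[C@]3(CCCC([C@@H]3C(C(=O)C(F)(F)F)C2=O)(C)C)C | intermediate (not isolated)
18 | 12-benzyloxy-6-diazoabieta-8,11,13-trien-7-one | CC(C)C1=CC2=C(C=C1OCc4ccccc4)[C@]3(CCCC([C@@H]3C(=[N+]=[N-])C2=O)(C)C)C | intermediate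
19 | ring-contracted aryl ketene (C7′=C6′=O) | CC(C)C1=CC2=C(C=C1OCc4ccccc4)[C@]3(CCCC([C@@H]3C2=C=O)(C)C)C | intermediate (not isolated)
20 | methyl 12-benzyloxy-5(6→7)abeoabieta-8,11,13-trien-6-oate (C7 epimers) | CC(C)C1=CC2=C(C=C1OCc4ccccc4)[C@]3(CCCC([C@@H]3C2C(=O)OC)(C)C)C | intermediate
21 | methyl 12-benzyloxy-7α-hydroxy-5(6→7)abeoabieta-8,11,13-trien-6-oate | CC(C)C1=CC2=C(C=C1OCc4ccccc4)[C@]3(CCCC([C@@H]3[C@]2(O)C(=O)OC)(C)C)C | intermediate
22 | 12-benzyloxy-5(6→7)abeoabieta-8,11,13-triene-6,7α-diol | CC(C)C1=CC2=C(C=C1OCc4ccccc4)[C@]3(CCCC([C@@H]3[C@]2(O)CO)(C)C)C | intermediate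
23 | 12-benzyloxy-7α-hydroxy-5(6→7)abeoabieta-8,11,13-trien-6-al | CC(C)C1=CC2=C(C=C1OCc4ccccc4)[C@]3(CCCC([C@@H]3[C@]2(O)C=O)(C)C)C | intermediate
24 | 12-benzyloxy-6,6-dimethoxy-5(6→7)abeoabieta-8,11,13-trien-7α-ol | CC(C)C1=CC2=C(C=C1OCc4ccccc4)[C@]3(CCCC([C@@H]3[C@]2(O)C(OC)OC)(C)C)C | intermediate
25 | 6,6-dimethoxy-5(6→7)abeoabieta-8,11,13-triene-7α,12-diol | CC(C)C1=CC2=C(C=C1O)[C@]3(CCCC([C@@H]3[C@]2(O)C(OC)OC)(C)C)C | intermediate
26 | 7α-hydroxy-6,6-dimethoxy-5(6→7)abeoabieta-8,13-diene-11,12-dione | CC(C)C1=CC2=C(C(=O)C1=O)[C@]3(CCCC([C@@H]3[C@]2(O)C(OC)OC)(C)C)C | intermediate (not isolated)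
27 | 6,6-dimethoxy-14-(pentafluorophenylsulfanyl)-5(6→7)abeoabieta-8,11,13-triene-7α,11,12-triol | CC(C)C1=C(Sc4c(F)c(F)c(F)c(F)c4F)C2=C(C(O)=C1O)[C@]3(CCCC([C@@H]3[C@]2(O)C(OC)OC)(C)C)C | intermediate (not isolated)
28 | 7α-hydroxy-6,6-dimethoxy-14-(pentafluorophenylsulfanyl)-5(6→7)abeoabieta-8,13-diene-11,12-dione | CC(C)C1=C(Sc4c(F)c(F)c(F)c(F)c4F)C2=C(C(=O)C1=O)[C@]3(CCCC([C@@H]3[C@]2(O)C(OC)OC)(C)C)C | intermediate (not isolated)
29 | 7α,12-dihydroxy-6,6-dimethoxy-5(6→7)abeoabieta-8,12-diene-11,14-dione | CC(C)C=1C(=O)C2=C(C(=O)C=1O)[C@]3(CCCC([C@@H]3[C@]2(O)C(OC)OC)(C)C)C | intermediate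
30 | (5+2) cycloadduct, 18-OTBDPS tetraene chain, free 11′-enol, 7′α-OH, 6′-dimethyl acetal | C/C(CO[Si](c1ccccc1)(c1ccccc1)C(C)(C)C)=C\CC/C(C)=C/CC/C(C)=C/C/C=C(\C)[C@@H]1C[C@@]23C(=O)[C@]1(C(C)C)C(=O)C(O)=C2[C@@]1(C)CCCC(C)(C)[C@@H]1[C@]3(O)C(OC)OC | intermediate
31 | 11′-O-methoxymethyl ether of 30 | C/C(CO[Si](c1ccccc1)(c1ccccc1)C(C)(C)C)=C\CC/C(C)=C/CC/C(C)=C/C/C=C(\C)[C@@H]1C[C@@]23C(=O)[C@]1(C(C)C)C(=O)C(OCOC)=C2[C@@]1(C)CCCC(C)(C)[C@@H]1[C@]3(O)C(OC)OC | intermediate
32 | 18-allylic alcohol on the protected core | C/C(CO)=C\CC/C(C)=C/CC/C(C)=C/C/C=C(\C)[C@@H]1C[C@@]23C(=O)[C@]1(C(C)C)C(=O)C(OCOC)=C2[C@@]1(C)CCCC(C)(C)[C@@H]1[C@]3(O)C(OC)OC | intermediate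
33 | (3S,4S)-3,4-epoxy-18-ol on the protected core | OC[C@]1(C)O[C@H]1CC/C(C)=C/CC/C(C)=C/C/C=C(\C)[C@@H]1C[C@@]23C(=O)[C@]1(C(C)C)C(=O)C(OCOC)=C2[C@@]1(C)CCCC(C)(C)[C@@H]1[C@]3(O)C(OC)OC | intermediate
34 | (3S,4S)-3,4-epoxide 18-O-TBS ether on the protected core (key-step precursor) | CC(C)(C)[Si](C)(C)OC[C@]1(C)O[C@H]1CC/C(C)=C/CC/C(C)=C/C/C=C(\C)[C@@H]1C[C@@]23C(=O)[C@]1(C(C)C)C(=O)C(OCOC)=C2[C@@]1(C)CCCC(C)(C)[C@@H]1[C@]3(O)C(OC)OC | intermediate
35 | 3β-hydroxy-18-(TBS-oxy)labda-8(17),12E-diene on the protected core (key-step product) | C=C1CC[C@@H]2[C@](C)(CC[C@H](O)[C@@]2(C)CO[Si](C)(C)C(C)(C)C)[C@H]1C/C=C(\C)[C@@H]1C[C@@]23C(=O)[C@]1(C(C)C)C(=O)C(OCOC)=C2[C@@]1(C)CCCC(C)(C)[C@@H]1[C@]3(O)C(OC)OC | intermediate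
36 | 3β-O-(imidazol-1-ylthiocarbonyl) derivative of 35 | C=C1CC[C@@H]2[C@](C)(CC[C@H](OC(=S)n3ccnc3)[C@@]2(C)CO[Si](C)(C)C(C)(C)C)[C@H]1C/C=C(\C)[C@@H]1C[C@@]23C(=O)[C@]1(C(C)C)C(=O)C(OCOC)=C2[C@@]1(C)CCCC(C)(C)[C@@H]1[C@]3(O)C(OC)OC | intermediate
37 | 18-(TBS-oxy)labda-8(17),12E-diene on the protected core | C=C1CC[C@@H]2[C@](C)(CCC[C@@]2(C)CO[Si](C)(C)C(C)(C)C)[C@H]1C/C=C(\C)[C@@H]1C[C@@]23C(=O)[C@]1(C(C)C)C(=O)C(OCOC)=C2[C@@]1(C)CCCC(C)(C)[C@@H]1[C@]3(O)C(OC)OC | intermediate
38 | labda-8(17),12E-dien-18-ol on the protected core | C=C1CC[C@@H]2[C@](C)(CCC[C@@]2(C)CO)[C@H]1C/C=C(\C)[C@@H]1C[C@@]23C(=O)[C@]1(C(C)C)C(=O)C(OCOC)=C2[C@@]1(C)CCCC(C)(C)[C@@H]1[C@]3(O)C(OC)OC | intermediate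
39 | labda-8(17),12E-dien-18-al on the protected core | C=C1CC[C@@H]2[C@](C)(CCC[C@@]2(C)C=O)[C@H]1C/C=C(\C)[C@@H]1C[C@@]23C(=O)[C@]1(C(C)C)C(=O)C(OCOC)=C2[C@@]1(C)CCCC(C)(C)[C@@H]1[C@]3(O)C(OC)OC | intermediate
40 | labda-8(17),12E-dien-18-oic acid on the protected core | C=C1CC[C@@H]2[C@](C)(CCC[C@@]2(C)C(=O)O)[C@H]1C/C=C(\C)[C@@H]1C[C@@]23C(=O)[C@]1(C(C)C)C(=O)C(OCOC)=C2[C@@]1(C)CCCC(C)(C)[C@@H]1[C@]3(O)C(OC)OC | intermediate
41 | CNP0124601.1 | C=C1CC[C@@H]2[C@](C)(CCC[C@@]2(C)C(=O)O)[C@H]1C/C=C(\C)[C@@H]1C[C@@]23C(=O)[C@]1(C(C)C)C(=O)C(O)=C2[C@@]1(C)CCCC(C)(C)[C@@H]1[C@]3(O)C=O | target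

**Step count**

Total: 32 steps. Longest linear sequence: 27 steps (steps 6–32, from dehydroabietic acid).

**Steps most likely to fail**

Step 26 (radical bicyclisation on the adduct). Cp2TiCl may reduce the α-alkoxy enone or the strained bridging ketone of the core. The C4 radical may be captured by titanium and eliminated before it closes ring A. Closure may also take place with the silyloxymethyl group axial. The fallback moves the bicyclisation in front of the cycloaddition, onto a substrate whose only other functional group is the sulfone-masked diene. It sets out from hydroxy sulfolene 5. Sharpless epoxidation with L-(+)-diethyl tartrate would give the (2S,3S)-epoxy alcohol F1, and silylation with TBSCl the silyl ether F2. The same Cp2TiCl cascade would give the 3β-hydroxy decalin sulfolene F3. Thermolysis in toluene at 110 °C would release the labdatriene F4, and the BF3-promoted (5+2) cycloaddition of F4 with hydroxyquinone 29 would give the enol adduct F5. Methoxymethylation of the enol of F5 returns to the route at 35.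

Step 21 ((5+2) cycloaddition). BF3 may ionise the dimethyl acetal or trigger a 1,2-shift of the α-hydroxy acetal, and (4+2) addition across the quinone or attack on the β-face may compete. The fallback carries C6′ through the cycloaddition at the alcohol oxidation level, so that no acetal meets the Lewis acid. It sets out from diol 22. Selective silylation of the primary hydroxyl would give the TBS ether F6 and hydrogenolysis the phenol F7. The one-pot oxidation of step 20, through the ortho-quinone F8, the thio-catechol F9 and the thio-ortho-quinone F10, would give the acetal-free hydroxyquinone F11. Cycloaddition of F11 with 7 would give the adduct F12 and methoxymethylation the enol ether F13. HF·pyridine would remove the primary TBS group in the presence of the TBDPS ether to give the alcohol F14, and Parikh–Doering oxidation would give the aldehyde F15. Acetalisation of F15 as in step 18 returns to the route at 31.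

Step 15 (enolate hydroxylation at C7′). The oxidant may attack both faces of the enolate, or the enolate may add to the sulfonimine by-product; this is the only core stereocentre of the fragment set by substrate control. The fallback replaces enolate oxidation by dihydroxylation of an alkene. It sets out from ester 20. LiAlH4 would give the primary alcohol F16, mesylation the mesylate F17, and E2 elimination with KOtBu the exocyclic styrene F18. Dihydroxylation of F18 with catalytic OsO4 and N-methylmorpholine N-oxide, the bulky osmium reagent adding to the α-face anti to the β-methyl groups, returns to the route at diol 22.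

**Further compounds**

F1 | step 26 | (2S,3S)-epoxy alcohol of hydroxy sulfolene 5 | OC[C@]1(C)O[C@H]1CC/C(C)=C/CC/C(C)=C/CC1C(C)=CCS1(=O)=O
F2 | step 26 | TBS ether of F1 | CC(C)(C)[Si](C)(C)OC[C@]1(C)O[C@H]1CC/C(C)=C/CC/C(C)=C/CC1C(C)=CCS1(=O)=O
F3 | step 26 | 3β-hydroxy-18-(TBS-oxy) decalin with exocyclic methylene and the sulfolene on C11 | C=C1CC[C@@H]2[C@](C)(CC[C@H](O)[C@@]2(C)CO[Si](C)(C)C(C)(C)C)[C@H]1CC1C(C)=CCS1(=O)=O
F4 | step 26 | 18-(TBS-oxy)labda-8(17),12E,14-trien-3β-ol | C=C1CC[C@@H]2[C@](C)(CC[C@H](O)[C@@]2(C)CO[Si](C)(C)C(C)(C)C)[C@H]1C/C=C(\C)C=C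
F5 | step 26 | (5+2) adduct of F4 and 29 with free 11′-enol | C=C1CC[C@@H]2[C@](C)(CC[C@H](O)[C@@]2(C)CO[Si](C)(C)C(C)(C)C)[C@H]1C/C=C(\C)[C@@H]1C[C@@]23C(=O)[C@]1(C(C)C)C(=O)C(O)=C2[C@@]1(C)CCCC(C)(C)[C@@H]1[C@]3(O)C(OC)OC
F6 | step 21 | 12-benzyloxy-6-(TBS-oxy)-5(6→7)abeoabieta-8,11,13-trien-7α-ol | CC(C)C1=CC2=C(C=C1OCc4ccccc4)[C@]3(CCCC([C@@H]3[C@]2(O)CO[Si](C)(C)C(C)(C)C)(C)C)C
F7 | step 21 | 6-(TBS-oxy)-5(6→7)abeoabieta-8,11,13-triene-7α,12-diol | CC(C)C1=CC2=C(C=C1O)[C@]3(CCCC([C@@H]3[C@]2(O)CO[Si](C)(C)C(C)(C)C)(C)C)C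
F8 | step 21 | 7α-hydroxy-6-(TBS-oxy)-5(6→7)abeoabieta-8,13-diene-11,12-dione | CC(C)C1=CC2=C(C(=O)C1=O)[C@]3(CCCC([C@@H]3[C@]2(O)CO[Si](C)(C)C(C)(C)C)(C)C)C
F9 | step 21 | 14-(pentafluorophenylsulfanyl) catechol of the TBS series | CC(C)C1=C(Sc4c(F)c(F)c(F)c(F)c4F)C2=C(C(O)=C1O)[C@]3(CCCC([C@@H]3[C@]2(O)CO[Si](C)(C)C(C)(C)C)(C)C)C
F10 | step 21 | 14-(pentafluorophenylsulfanyl) ortho-quinone of the TBS series | CC(C)C1=C(Sc4c(F)c(F)c(F)c(F)c4F)C2=C(C(=O)C1=O)[C@]3(CCCC([C@@H]3[C@]2(O)CO[Si](C)(C)C(C)(C)C)(C)C)C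
F11 | step 21 | 7α,12-dihydroxy-6-(TBS-oxy)-5(6→7)abeoabieta-8,12-diene-11,14-dione | CC(C)C=1C(=O)C2=C(C(=O)C=1O)[C@]3(CCCC([C@@H]3[C@]2(O)CO[Si](C)(C)C(C)(C)C)(C)C)C
F12 | step 21 | (5+2) adduct of F11 and 7 with free 11′-enol and 6′-OTBS | C/C(CO[Si](c1ccccc1)(c1ccccc1)C(C)(C)C)=C\CC/C(C)=C/CC/C(C)=C/C/C=C(\C)[C@@H]1C[C@@]23C(=O)[C@]1(C(C)C)C(=O)C(O)=C2[C@@]1(C)CCCC(C)(C)[C@@H]1[C@]3(O)CO[Si](C)(C)C(C)(C)C
F13 | step 21 | 11′-O-methoxymethyl ether of F12 | C/C(CO[Si](c1ccccc1)(c1ccccc1)C(C)(C)C)=C\CC/C(C)=C/CC/C(C)=C/C/C=C(\C)[C@@H]1C[C@@]23C(=O)[C@]1(C(C)C)C(=O)C(OCOC)=C2[C@@]1(C)CCCC(C)(C)[C@@H]1[C@]3(O)CO[Si](C)(C)C(C)(C)C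
F14 | step 21 | 6′-primary alcohol from F13 | C/C(CO[Si](c1ccccc1)(c1ccccc1)C(C)(C)C)=C\CC/C(C)=C/CC/C(C)=C/C/C=C(\C)[C@@H]1C[C@@]23C(=O)[C@]1(C(C)C)C(=O)C(OCOC)=C2[C@@]1(C)CCCC(C)(C)[C@@H]1[C@]3(O)CO
F15 | step 21 | 6′-aldehyde from F14 | C/C(CO[Si](c1ccccc1)(c1ccccc1)C(C)(C)C)=C\CC/C(C)=C/CC/C(C)=C/C/C=C(\C)[C@@H]1C[C@@]23C(=O)[C@]1(C(C)C)C(=O)C(OCOC)=C2[C@@]1(C)CCCC(C)(C)[C@@H]1[C@]3(O)C=O
F16 | step 15 | 12-benzyloxy-5(6→7)abeoabieta-8,11,13-trien-6-ol (C7 epimers) | CC(C)C1=CC2=C(C=C1OCc4ccccc4)[C@]3(CCCC([C@@H]3C2CO)(C)C)C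
F17 | step 15 | methanesulfonate of F16 | CC(C)C1=CC2=C(C=C1OCc4ccccc4)[C@]3(CCCC([C@@H]3C2COS(C)(=O)=O)(C)C)C
F18 | step 15 | 12-benzyloxy-5(6→7)abeoabieta-6(7),8,11,13-tetraene (exocyclic C7′=C6′ methylene) | CC(C)C1=CC2=C(C=C1OCc4ccccc4)[C@]3(CCCC([C@@H]3C2=C)(C)C)C
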